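- At late times the gamma run looks finished: its target climbs from 0.0632 M to 0.0659 M between 14 h and 17 h. The alpha run, with more free catalyst, stands higher at 0.0742 M, so the flat top need not be an equilibrium.

common to all: starting material 0.150 M
- gamma: free catalyst 7.50 × 10⁻⁴ M
- alpha: free catalyst 0.00110 M
- beta: free catalyst 7.50 × 10⁻⁴ M; time 51 h

| run | time / h | [target] / M |
|---|---|---|
| gamma run | 0.61 | 0.0060 |
| gamma run | 1.8 | 0.0164 |
| gamma run | 3.5 | 0.0285 |
| gamma run | 5.6 | 0.0403 |
| gamma run | 8.0 | 0.0497 |
| gamma run | 11 | 0.0587 |
| gamma run | 14 | 0.0632 |
| gamma run | 17 | 0.0659 |
| alpha run | 0.61 | 0.0070 |
| alpha run | 1.8 | 0.0193 |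
| alpha run | 3.5 | 0.0338 |
| alpha run | 5.6 | 0.0481 |
| alpha run | 8.0 | 0.0581 |
| alpha run | 11 | 0.0668 |
| alpha run | 14 | 0.0716 |
| alpha run | 17 | 0.0742 |

(scatter of a reading: 4 × 10⁻⁴ M)

* apparent order in [free catalyst] of the starting rate, round the charge of the gamma run (the rate where two percent of its starting material have turned into target)
* target in the beta run at 51 h, as a share of the starting material charged

- Overall: starting material -> target, with free catalyst as catalyst.
- Constant volume, constant temperature.
- Readings of a species count what is bound in complexes too.
- An order is taken over about fifteen percent of the charge, up and down.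

- The reckoning here starts with the main step: starting material turns into target in pseudo-first-order fashion, with a constant of 0.0656 h⁻¹ read from the first gamma reading. The beta run repeats the gamma charge, so this step by itself gives 96.5% at 51 h.
- One more process is then added: target leaves at a rate proportional to its own amount. Near the last gamma readings the main step makes 0.00356 M h⁻¹, whereas target rises by 9.00 × 10⁻⁴ M h⁻¹. The gap divided by the mean target gives 0.0412 h⁻¹, the loss constant: the fraction of the target lost per hour.
- The same reckoning on the alpha run reads 0.0362 h⁻¹, so this reading does not rise with the catalyst charge. With the loss included, the beta share drops to 23.4%.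
- Last comes the catalyst. The alpha-to-gamma ratio of target at 1.8 h gives an order of 0.425, and this leaves the beta number unchanged, since the beta charge is the gamma charge.
- The forecast gives an order of 0.46 (0.36 to 0.56) and a share of 48.5% (46.5% to 52%), which stands above the reckoning here. Its ground: “A true equilibrium would give the same plateau in both runs, so the catalyst is probably dying.”
- The flask gives an order of 0.57 and a share of 28.4%.

    2 free catalyst ⇌ catalyst dimer, settled at all times (12200 L mol⁻¹)
    free catalyst + starting material → target + free catalyst (435.6 L mol⁻¹ h⁻¹)
    free catalyst + target ⇌ catalyst-product complex, settled at all times (31.20 L mol⁻¹)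
    target → decomposed product (0.03600 h⁻¹)

- The path from target to decomposed product is the main reason for the low share: the beta run holds 28.4% with that path and 91.6% with it taken away. The loss constant, a reading from the gamma run, gives target an estimated mean life of 24.3 h, shorter than the 51 h of the beta run.

Readings and results were computed for an exercise; the scatter is artificial.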